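The overall equation holds [starting material] + [product] at its charge, and [coupling partner] + [product] likewise, as long as no other channel consumes either. In the zeta run, the reading of 0.0535 M at 18 min then leaves 0.0965 M of starting material, the limiting reagent by charge, and 0.112 M of coupling partner.

| flask | starting material | coupling partner | time |
|---|---|---|---|
| zeta | 0.150 M | 0.165 M |  |
| eta | 0.0900 M | 0.105 M |  |
| epsilon | 0.150 M | 0.330 M |  |
| gamma | 0.150 M | 0.165 M | 36 min |

| run | time / min | [product] / M |
|---|---|---|
| zeta run | 0.80 | 0.0064 |
| zeta run | 2.4 | 0.0077 |
| zeta run | 4.6 | 0.0180 |
| zeta run | 7.4 | 0.0358 |
| zeta run | 11 | 0.0432 |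
| zeta run | 14 | 0.0483 |
| zeta run | 18 | 0.0535 |
| eta run | 0.80 | 8 × 10⁻⁴ |
| eta run | 2.4 | 0.0021 |
| eta run | 4.6 | 0.0110 |
| eta run | 7.4 | 0.0219 |
| eta run | 11 | 0.0236 |
| eta run | 14 | 0.0286 |
| eta run | 18 | 0.0314 |
| epsilon run | 0.80 | 0.0034 |
| epsilon run | 2.4 | 0.0104 |
| epsilon run | 4.6 | 0.0327 |
| epsilon run | 7.4 | 0.0485 |
| epsilon run | 11 | 0.0579 |
| epsilon run | 14 | 0.0684 |
| epsilon run | 18 | 0.0748 |

(standard deviation of a reading: 0.002 M)

* reaction order in [coupling partner] at the outset, round the charge of the zeta run, defined at two percent of the starting material turned into product
* reaction order in [starting material] at the outset, round the charge of the zeta run, defined at two percent of the starting material turned into product (one fixed amount of product, the same in the runs compared)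
* product in the gamma run at 36 min, as a share of the starting material charged

- Overall: starting material + coupling partner -> product.
- Constant volume, constant temperature.
- Readings of a species count what is bound in complexes too.
- "The second partner" is coupling partner.
- An order is taken over about fifteen percent of the charge, up and down.

Those remainders do not go with the rate. In the zeta run, product forms on average at 0.00394 M/min between 4.6 min and 11 min, but at 0.00147 M/min between 11 min and 18 min, a fall by a factor of 2.68. A rate proportional to both concentrations loses a factor of 2.30 over the whole balance from the start to 18 min, which is less than that fall between two windows. So this reckoning treats the late rate as fading on its own clock. The fade lifetime, the time in which the late rate drops by a factor of e, is the distance between the window centres divided by the logarithm of the fall: 6.81 min, as read from the zeta readings.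

The gamma run has the charge of the zeta run, so it is taken to follow the zeta readings up to 18 min. The rate there, carried forward from the second window, is 8.80 × 10⁻⁴ M/min. The remaining 2.64 lifetimes add 0.00556 M, which gives a share of 39.4% at 36 min. The forecast, holding that “Depletion alone cannot explain that drop”, gives orders of 0.5 in coupling partner and 1.4 in starting material, and a share of 45% (40% to 52%), higher than this reckoning.

The gamma run gives a product share of 34.5% at 36 min; round the charge of the zeta run, the orders at the outset are 0.47 in coupling partner and 0.42 in starting material.

starting material ⇌ intermediate + by-product (0.1998 /min, 0.8520 /M/min); intermediate + coupling partner → product (3.690 /M/min); 2 starting material ⇌ idle substrate dimer, settled at all times (17.40 /M); coupling partner → lost reagent (0.1422 /min) That share is 0.0517 M, which lies 0.00182 M below the zeta reading at 18 min, a gap smaller than the scatter of 0.002 M. The epsilon run reaches a quarter of its starting material charged as product at 5.66 min and half at 17.7 min. Its rate read between 4.6 min and 7.4 min is 0.00564 M/min, and the fade lifetime from the zeta readings turns that rate into a gain of 0.0319 M between those two times, against 0.0375 M made in the epsilon run.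

The data are calculated with constants of no real substance.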